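## Analysis of the target

The target is a (2S)-flavanone (2-phenylchroman-4-one, rings A, B and C) whose ring A is fully substituted: hydroxyl at C5, methoxy at C7, and two identical arms at C6 and C8. Each arm is CH2–ring D–CH2–ring E. Ring D is a phenol bound to the ring A methylene through the carbon ortho to its hydroxyl and to a second methylene through the carbon para to that hydroxyl. Ring E is a phenol bound to this second methylene through the carbon ortho to its own hydroxyl. C2 is the only stereocentre, so no relative configuration has to be set, but it is labile: base opens ring C by a retro-oxa-Michael reaction to an achiral chalcone, so C2 is best carried through from a natural flavanone and kept away from strong base. The sensitive groups are five phenols on electron-rich rings (oxidation, quinone methide formation), a ketone with acidic hydrogens at C3, and four diarylmethane links that hot strong acid can cleave. The difficulty is regiochemical: four aryl–CH2–aryl bonds must be placed exactly, two of them at the crowded C6 and C8 positions and two at the ortho carbon of ring E, where ordinary electrophilic benzylation of a phenol gives para-rich mixtures and oligomers. The strategy rests on ring E: its hydroxyl-bearing carbon and its methylene-bearing carbon are neighbours, which is the pattern an oxygen-to-ortho-carbon [2,3]-sigmatropic shift delivers. Ring E can therefore be phenol itself, first bound through oxygen to a sulfur that sits on the ring D para methylene.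

## Retrosynthetic reasoning

**17 to 16.** The last operation only unmasks the C5 hydroxyl and the two ring D hydroxyls of 16 from their methoxymethyl acetals. Acetals are chosen because acid removes them, and the flavanone C2 tolerates dilute acid far better than base. The forward step has to cleave three acetals without opening ring C or cleaving a diarylmethane link.

**16 to 15.** Each ring D–CH2–ring E methylene of 16 is traced back to a carbon that still carries a phenylsulfanyl group, as in 15. These two C–S bonds are what the carbon–carbon bond formation leaves behind. Their removal erases the only uncontrolled stereocentres of the route and has to spare the ketone, the benzylic C2–O bond and the acetals, which points to a radical chain and not to hydride or dissolving metal.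

**15 to 11 and 12.** The two bonds between the sulfur-bearing benzylic carbons and the ortho carbons of ring E are cut. This is the one connection whose regiochemistry cannot be bought or dictated by blocked positions, and cutting here reveals phenol 12 as ring E and the bis(benzylic phenyl sulfide) 11. In the forward direction each sulfur is made electrophilic, takes up 12 through oxygen, and the benzylic ylide hands its carbon to the ortho position within a five-atom array. This demands that every other hydroxyl of 11 is capped, so that only 12 can bind to sulfur. It also demands that the second sulfur substituent has no alpha hydrogen, hence phenyl.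

**11 to 9 and 10.** The C6–CH2 and C8–CH2 bonds are cut so that ring A carries the halogens (diiodide 9) and the arm is the nucleophile (benzylzinc chloride 10). The reverse polarity would put a benzylic leaving group on a phloroglucinol-type ring, where it ionises uncontrollably. An aryl iodide on ring A is stable, and a benzylzinc reagent tolerates the ketone. The forward reaction is a twofold sp2–sp3 coupling at iodides that each have two ortho oxygen substituents, and it must leave the benzylic C–S bonds untouched.

**9 to 8 to 7.** The C5 acetal and the two C–I bonds are removed in turn, leading to (S)-pinostrobin 7. This natural flavanone supplies rings A, B and C, the C7 methoxy group and the (S)-C2 centre. Its ring A has only C6 and C8 open, so the iodination needs no regiocontrol.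

**10 to 6, 5, 4, 3, then 1 and 2.** The zinc reagent 10 comes from chloride 6, which is reached through alcohol 5 and the protected aldehyde 4 from aldehyde 3. The C–S bond of 3 is cut to thiophenol 2 and the chloromethyl salicylaldehyde 1. Compound 1 already holds the 1,2,4-pattern of ring D: the hydroxyl, an ortho one-carbon unit that becomes the CH2 bound to ring A, and a para chloromethyl group that takes the sulfur.

## Alternatives that were turned down

**Alternative 1:** The bonds between the C6 and C8 methylenes and ring D are cut. The forward key step is a cathodic cross-electrophile coupling (NiBr2 with a bipyridine ligand) of the 5-O-acetyl-6,8-bis(chloromethyl) derivative A2 of 7 with two molecules of the aryl bromide A3, which already holds rings D and E. It would give the protected target A1.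
- In its favour: rings D and E arrive together, no organometallic reagent is prepared, only deprotection follows, and the reaction type has general precedent for benzyl chlorides with aryl bromides. On precedent of the key step it is stronger than the chosen route.
- Against it: each chloromethyl group of A2 sits between two ortho oxygens and para to a third, so it ionises readily. Solvolysis, oligomerisation and reductive homocoupling would compete with a slow oxidative addition of the electron-rich, ortho-alkoxy bromide A3. The aryl ketone is also reducible at the cathode.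
- It does not solve the ortho link of ring E. It moves that problem into the synthesis of A3, which needs a prefunctionalised phenol and several steps of its own, and the acetate and acetals of A1 need two deprotection modes.
- The chosen route offers in its place a stable aryl iodide on ring A and phenol itself as ring E.

**Alternative 2:** Ring A is built from scratch. Heating the arm-bearing 3-ethoxycyclobutenone A5 with the arm-bearing methoxyalkyne A6 (a Danheiser-type benzannulation through vinylketene, [2+2] addition, ring opening and six-electron closure) would give the pentasubstituted phenol A4, which has only C4a unsubstituted.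
- In its favour: the substitution pattern of ring A is fixed by the connectivity of two fragments, and the key step needs no reagent. On regiochemical certainty for ring A it is as strong as anything available.
- Against it: that certainty is not needed here, because 7 already has exactly two open positions on ring A.
- A5 and A6 each require a complete arm attached to a strained or sensitive function.
- After A4, ring C, the ketone and the C2 stereocentre would all still have to be made, by acylation at C4a and an enantioselective oxa-Michael closure. The ethyl ether would also have to be told apart from the methyl ether.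
- It is far longer, and it replaces a purchased stereocentre by one that must be induced.

**Alternative 3:** Ring C is closed last at the flavone oxidation level. The symmetrical 2-iodoresorcinol A8, carbon monoxide A9 and phenylacetylene A10 would combine under PdCl2(PPh3)2 catalysis (carbonylative coupling followed by 6-endo oxa-Michael closure) to the flavone A7.
- In its favour: three bonds and a ring form in one step, the symmetry of A8 makes the two hydroxyls equivalent, and a flavone cannot racemise. On robustness toward base it is stronger than the chosen route.
- Against it: A7 has no C2 stereocentre. An enantioselective conjugate reduction of a hindered, chelated 5-hydroxyflavone would be needed late, with over-reduction of the ketone as a standing risk.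
- The iodide of A8 is flanked by two hydroxyls, and 5-exo closure to an aurone competes with the desired 6-endo closure.
- A8 still requires both arms to be installed on a phloroglucinol ring, so nothing is saved on the arm problem.
- The chosen route keeps the natural configuration and spends its risk on a single bond-forming step.

Key step: step 8

Assumption: commercial pinostrobin is taken to be the natural (2S) enantiomer in high enantiomeric purity; the route never creates C2 and only has to preserve it.

## Route

**Step 1**
Reactants: 1 5-(chloromethyl)-2-hydroxybenzaldehyde; 2 thiophenol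
Product: 3 2-hydroxy-5-[(phenylsulfanyl)methyl]benzaldehyde
Conditions: Et3N, CH2Cl2, 0 °C to rt
Reagents that add atoms: none
Why: Thiolate substitution at the benzylic chloride (SN2, or addition to the para-quinone methide that the phenoxide can expel); the soft thiolate outruns the phenoxide oxygen, so sulfur enters at the future ring D para methylene.

**Step 2**
Reactants: 3 2-hydroxy-5-[(phenylsulfanyl)methyl]benzaldehyde
Product: 4 2-(methoxymethoxy)-5-[(phenylsulfanyl)methyl]benzaldehyde
Conditions: MOMCl, iPr2NEt, CH2Cl2, 0 °C to rt
Reagents that add atoms: chloromethyl methyl ether (MOMCl), COCCl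
Why: Williamson-type O-alkylation of the salicylaldehyde phenoxide by the chloromethyl ether; the aryl benzyl sulfide is too weak a nucleophile to interfere, and the acetal later keeps the ring D oxygen away from the activated sulfur.

**Step 3**
Reactants: 4 2-(methoxymethoxy)-5-[(phenylsulfanyl)methyl]benzaldehyde
Product: 5 {2-(methoxymethoxy)-5-[(phenylsulfanyl)methyl]phenyl}methanol
Conditions: NaBH4, MeOH, 0 °C
Reagents that add atoms: none
Why: Hydride reduction of an aryl aldehyde; sulfide and acetal are inert to NaBH4.

**Step 4**
Reactants: 5 {2-(methoxymethoxy)-5-[(phenylsulfanyl)methyl]phenyl}methanol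
Product: 6 2-(chloromethyl)-1-(methoxymethoxy)-4-[(phenylsulfanyl)methyl]benzene
Conditions: MsCl, Et3N, LiCl, THF, 0 °C to rt
Reagents that add atoms: lithium chloride, [Li+].[Cl-]; methanesulfonyl chloride, CS(=O)(=O)Cl (either chloride can end up on carbon)
Why: Sulfonylation of the benzylic alcohol and SN2 displacement of the mesylate by chloride under basic conditions, so the acid-labile acetal survives; oxidising or acidic chlorinating agents are avoided because of the sulfide and the acetal.

**Step 5**
Reactants: 7 (S)-pinostrobin, (2S)-5-hydroxy-7-methoxy-2-phenylchroman-4-one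
Product: 8 (2S)-5-hydroxy-6,8-diiodo-7-methoxy-2-phenylchroman-4-one
Conditions: NIS (2.2 equiv), DMF, 0 °C to rt, dark
Reagents that add atoms: N-iodosuccinimide (NIS), O=C1CCC(=O)N1I
Why: Electrophilic aromatic iodination; C6 and C8 are the only free positions of ring A and each is ortho or para to all three ring oxygens, while the neutral medium leaves C2 and C3 alone.

**Step 6**
Reactants: 8 (2S)-5-hydroxy-6,8-diiodo-7-methoxy-2-phenylchroman-4-one
Product: 9 (2S)-6,8-diiodo-7-methoxy-5-(methoxymethoxy)-2-phenylchroman-4-one
Conditions: MOMCl, iPr2NEt, Bu4NI (cat.), CH2Cl2, 0 to 40 °C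
Reagents that add atoms: chloromethyl methyl ether (MOMCl), COCCl
Why: O-Alkylation of the hydrogen-bonded phenol by the small, highly reactive halomethyl ether (iodide catalysis supplies the iodomethyl ether in the flask); a hindered amine in CH2Cl2 is too weak a base to open ring C, so C2 should keep its configuration.

**Step 7**
Reactants: 6 2-(chloromethyl)-1-(methoxymethoxy)-4-[(phenylsulfanyl)methyl]benzene (2.6 equiv); 9 (2S)-6,8-diiodo-7-methoxy-5-(methoxymethoxy)-2-phenylchroman-4-one
Product: 11 (2S)-7-methoxy-5-(methoxymethoxy)-6,8-bis{2-(methoxymethoxy)-5-[(phenylsulfanyl)methyl]benzyl}-2-phenylchroman-4-one, via arylmethylzinc chloride 10 (not isolated)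
Conditions: Zn dust, LiCl, THF, 25 °C; then 9, Pd(OAc)2 (cat.), SPhos (cat.), THF, 25 to 50 °C
Reagents that add atoms: none
Why: Zinc insertion into the benzylic chloride in the presence of LiCl gives 10, and a twofold Negishi sp2–sp3 coupling follows (oxidative addition of zerovalent palladium into each C–I bond, transmetalation, reductive elimination), the bulky biaryl phosphine coping with the two ortho oxygens at each iodide. The organozinc tolerates ketone, acetals and sulfides and the medium is neutral, so C2 is not touched.

**Step 8**
Reactants: 11 (2S)-7-methoxy-5-(methoxymethoxy)-6,8-bis{2-(methoxymethoxy)-5-[(phenylsulfanyl)methyl]benzyl}-2-phenylchroman-4-one; 12 phenol (6 equiv)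
Product: 15 (2S)-6,8-bis{5-[(2-hydroxyphenyl)(phenylsulfanyl)methyl]-2-(methoxymethoxy)benzyl}-7-methoxy-5-(methoxymethoxy)-2-phenylchroman-4-one (mixture of epimers at both sulfur-bearing carbons), via bis(chlorosulfonium) disuccinimidate 13 (not isolated), via bis(phenoxysulfonium) dichloride 14 (not isolated)
Conditions: 12 (excess), NCS (2.1 equiv), CH2Cl2, −40 °C; then Et3N, −40 to 0 °C
Reagents that add atoms: none
Why: Proposed new method: NCS chlorinates each sulfur to the chlorosulfonium ion of 13, phenol 12 exchanges at sulfur to the aryloxysulfonium ion of 14, and Et3N removes a benzylic proton, the only kind of hydrogen alpha to sulfur, to give a sulfonium ylide. The ylide carbon then bonds to the ortho carbon of the phenoxy group in a five-centre [2,3]-sigmatropic shift while the S–O bond breaks, and the cyclohexadienone so formed tautomerises to the phenol. The closest known reaction type is the Gassman ortho-alkylation of phenols, which runs through the same aryloxysulfonium ylides but is established for dialkyl sulfides; an aryl 4-alkoxybenzyl sulfide, present twice in one molecule, is the untested extension. No ring closes. The two sulfur-bearing carbons form without control beside the fixed (S)-C2, and the epimer mixture converges in step 9 when both carbons become CH2. The selectivity that counts is ortho against para on ring E, and it is secured because the new bond forms within the S–O–C(ipso)–C(ortho) array, which cannot reach the para carbon. The shift has to outrun chloride return to the benzylic carbon, heterolysis of the 4-alkoxybenzyl–sulfur bond and a [3,3] shift into the S-phenyl ring; therefore 12 is present in excess before NCS is added, the temperature is kept low and the base follows at once, which also limits the exposure of C2 to Et3N.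

**Step 9**
Reactants: 15 (2S)-6,8-bis{5-[(2-hydroxyphenyl)(phenylsulfanyl)methyl]-2-(methoxymethoxy)benzyl}-7-methoxy-5-(methoxymethoxy)-2-phenylchroman-4-one
Product: 16 (2S)-6,8-bis[5-(2-hydroxybenzyl)-2-(methoxymethoxy)benzyl]-7-methoxy-5-(methoxymethoxy)-2-phenylchroman-4-one
Conditions: Bu3SnH (excess), AIBN (cat.), toluene, 100 °C
Reagents that add atoms: none
Why: Radical chain desulfurisation: the stannyl radical attacks sulfur, the weak benzhydrylic C–S bond breaks to a doubly benzylic radical, and hydrogen transfer from Bu3SnH gives the CH2 group. Both uncontrolled centres vanish, and ketone, acetals and C2 are inert to stannyl radicals.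

**Step 10**
Reactants: 16 (2S)-6,8-bis[5-(2-hydroxybenzyl)-2-(methoxymethoxy)benzyl]-7-methoxy-5-(methoxymethoxy)-2-phenylchroman-4-one
Product: 17 5''-(2''''-hydroxybenzyl)uvarinol, (2S)-5-hydroxy-6,8-bis[2-hydroxy-5-(2-hydroxybenzyl)benzyl]-7-methoxy-2-phenylchroman-4-one
Conditions: HCl (aq.), MeOH/THF, 45 °C
Reagents that add atoms: none
Why: Acid-catalysed acetal exchange with methanol removes the three methoxymethyl groups; dilute acid at mild temperature should neither open ring C nor cleave the diarylmethane links, so the (S) configuration at C2 is retained.

## Compound list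

1 | 5-(chloromethyl)-2-hydroxybenzaldehyde | O=Cc1cc(CCl)ccc1O | starting material
2 | thiophenol | Sc1ccccc1 | starting material
3 | 2-hydroxy-5-[(phenylsulfanyl)methyl]benzaldehyde | O=Cc1cc(CSc2ccccc2)ccc1O | intermediate
4 | 2-(methoxymethoxy)-5-[(phenylsulfanyl)methyl]benzaldehyde | O=Cc1cc(CSc2ccccc2)ccc1OCOC | intermediate
5 | {2-(methoxymethoxy)-5-[(phenylsulfanyl)methyl]phenyl}methanol | OCc1cc(CSc2ccccc2)ccc1OCOC | intermediate
6 | 2-(chloromethyl)-1-(methoxymethoxy)-4-[(phenylsulfanyl)methyl]benzene | ClCc1cc(CSc2ccccc2)ccc1OCOC | intermediate
7 | (S)-pinostrobin, (2S)-5-hydroxy-7-methoxy-2-phenylchroman-4-one | O=C1C[C@@H](c2ccccc2)Oc2cc(OC)cc(O)c12 | starting material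
8 | (2S)-5-hydroxy-6,8-diiodo-7-methoxy-2-phenylchroman-4-one | O=C1C[C@@H](c2ccccc2)Oc2c(I)c(OC)c(I)c(O)c12 | intermediate
9 | (2S)-6,8-diiodo-7-methoxy-5-(methoxymethoxy)-2-phenylchroman-4-one | O=C1C[C@@H](c2ccccc2)Oc2c(I)c(OC)c(I)c(OCOC)c12 | intermediate
10 | {2-(methoxymethoxy)-5-[(phenylsulfanyl)methyl]benzyl}zinc chloride (not isolated) | Cl[Zn]Cc1cc(CSc2ccccc2)ccc1OCOC | intermediate
11 | (2S)-7-methoxy-5-(methoxymethoxy)-6,8-bis{2-(methoxymethoxy)-5-[(phenylsulfanyl)methyl]benzyl}-2-phenylchroman-4-one | O=C1C[C@@H](c2ccccc2)Oc2c(Cc3cc(CSc4ccccc4)ccc3OCOC)c(OC)c(Cc3cc(CSc4ccccc4)ccc3OCOC)c(OCOC)c12 | intermediate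
12 | phenol | Oc1ccccc1 | starting material
13 | bis(chlorosulfonium) disuccinimidate of 11, each sulfur S-chlorinated (not isolated) | O=C1C[C@@H](c2ccccc2)Oc2c(Cc3cc(C[S+](Cl)c4ccccc4)ccc3OCOC)c(OC)c(Cc3cc(C[S+](Cl)c4ccccc4)ccc3OCOC)c(OCOC)c12.O=C1CCC(=O)[N-]1.O=C1CCC(=O)[N-]1 | intermediate
14 | bis(phenoxysulfonium) dichloride of 11, each sulfur bearing a phenoxy group (not isolated) | O=C1C[C@@H](c2ccccc2)Oc2c(Cc3cc(C[S+](Oc4ccccc4)c4ccccc4)ccc3OCOC)c(OC)c(Cc3cc(C[S+](Oc4ccccc4)c4ccccc4)ccc3OCOC)c(OCOC)c12.[Cl-].[Cl-] | intermediate
15 | (2S)-6,8-bis{5-[(2-hydroxyphenyl)(phenylsulfanyl)methyl]-2-(methoxymethoxy)benzyl}-7-methoxy-5-(methoxymethoxy)-2-phenylchroman-4-one, epimer mixture at both sulfur-bearing carbons | O=C1C[C@@H](c2ccccc2)Oc2c(Cc3cc(C(Sc4ccccc4)c4ccccc4O)ccc3OCOC)c(OC)c(Cc3cc(C(Sc4ccccc4)c4ccccc4O)ccc3OCOC)c(OCOC)c12 | intermediate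
16 | (2S)-6,8-bis[5-(2-hydroxybenzyl)-2-(methoxymethoxy)benzyl]-7-methoxy-5-(methoxymethoxy)-2-phenylchroman-4-one | O=C1C[C@@H](c2ccccc2)Oc2c(Cc3cc(Cc4ccccc4O)ccc3OCOC)c(OC)c(Cc3cc(Cc4ccccc4O)ccc3OCOC)c(OCOC)c12 | intermediate
17 | 5''-(2''''-hydroxybenzyl)uvarinol, (2S)-5-hydroxy-6,8-bis[2-hydroxy-5-(2-hydroxybenzyl)benzyl]-7-methoxy-2-phenylchroman-4-one | COc1c(Cc2cc(Cc3ccccc3O)ccc2O)c(O)c2c(c1Cc1cc(Cc3ccccc3O)ccc1O)O[C@H](c1ccccc1)CC2=O | target

## Step count and least certain steps

Total: 10 steps. Longest linear sequence: 8 steps (steps 1, 2, 3, 4, 7, 8, 9, 10); the flavanone branch (steps 5 and 6) joins at step 7.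

**Step 8 (key step).**
- What may go wrong: the sulfonium stage may collapse before the shift. The 4-alkoxy group of ring D stabilises a benzylic cation, so heterolysis of the benzylic C–S bond with chloride return is a real risk, as is alkylation of phenol through a free cation with loss of ortho control. A [3,3] shift into the S-phenyl ring may also compete, and the second rearrangement may remain incomplete.
- Fallback, from 11 to 17: both phenylsulfanyl groups of 11 are exchanged for chloride with SO2Cl2 in CH2Cl2 at −78 °C in the presence of cyclohexene, which takes up the benzenesulfenyl chloride. This gives (2S)-6,8-bis[5-(chloromethyl)-2-(methoxymethoxy)benzyl]-7-methoxy-5-(methoxymethoxy)-2-phenylchroman-4-one F1, and puts the feared heterolysis to use. [2-(Methoxymethoxy)phenyl]zinc chloride F2 is made from commercial (methoxymethoxy)benzene by directed ortho-lithiation (n-BuLi, THF, 0 °C) and ZnCl2. A twofold Negishi coupling of F2 with the benzylic chlorides of F1 (Pd(OAc)2, SPhos, THF, 25 °C) gives the pentakis(methoxymethyl) ether of the target, F3; ring E is ortho-linked because the zinc sits next to the directing ether. Acidic methanol as in step 10 then removes all five acetals, and the route is rejoined at 17 without step 9.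

**Step 7.**
- What may go wrong: slow oxidative addition or reductive elimination at iodides that each have two ortho oxygens, so that protodeiodination and homocoupling of the benzylzinc reagent take over, or the second coupling stalls after the first arm is in place.
- Fallback, from 3 and 7 to 11: aldehyde 3 is reduced with NaBH4 to 2-(hydroxymethyl)-4-[(phenylsulfanyl)methyl]phenol F4. Heating 7 with excess F4 and ZnCl2 in dioxane alkylates C6 and C8 by electrophilic substitution through the ortho-quinone methide, the way C-benzylated flavanones are classically assembled. This gives (2S)-5-hydroxy-6,8-bis{2-hydroxy-5-[(phenylsulfanyl)methyl]benzyl}-7-methoxy-2-phenylchroman-4-one F5. Threefold etherification of F5 with MOMCl and iPr2NEt returns to the route at 11.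

**Step 9.**
- What may go wrong: hydrogen transfer to the stabilised diarylmethyl radicals is slow, so radical dimerisation or incomplete cleavage of the second C–S bond may result.
- Fallback, from 15 to 16: hydrogenolysis of both C–S bonds over Raney nickel (Ni) that has been deactivated by brief reflux in acetone, in EtOH/THF at rt, which replaces the radical chain by a surface reaction. This fallback makes no new compound (F0).

**Step 6.**
- What may go wrong: incomplete etherification of the hydroxyl that is hydrogen-bonded to the ketone and flanked by the C6 iodine. Forcing it with a stronger base would open ring C by retro-oxa-Michael reaction and erode the configuration at C2.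
- Fallback, from 7 to 9: the order is reversed and base is avoided. Compound 7 is first etherified by acetal exchange (dimethoxymethane, P2O5, CHCl3, rt) to (2S)-7-methoxy-5-(methoxymethoxy)-2-phenylchroman-4-one F6, where no iodine hinders the hydroxyl. F6 is then diiodinated at C6 and C8 with I2 and AgO2CCF3 over NaHCO3 in CH2Cl2, which returns to the route at 9.

## Further compounds

F1 | step 8 | (2S)-6,8-bis[5-(chloromethyl)-2-(methoxymethoxy)benzyl]-7-methoxy-5-(methoxymethoxy)-2-phenylchroman-4-one | O=C1C[C@@H](c2ccccc2)Oc2c(Cc3cc(CCl)ccc3OCOC)c(OC)c(Cc3cc(CCl)ccc3OCOC)c(OCOC)c12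
F2 | step 8 | [2-(methoxymethoxy)phenyl]zinc chloride | COCOc1ccccc1[Zn]Cl
F3 | step 8 | (2S)-7-methoxy-5-(methoxymethoxy)-6,8-bis{2-(methoxymethoxy)-5-[2-(methoxymethoxy)benzyl]benzyl}-2-phenylchroman-4-one | O=C1C[C@@H](c2ccccc2)Oc2c(Cc3cc(Cc4ccccc4OCOC)ccc3OCOC)c(OC)c(Cc3cc(Cc4ccccc4OCOC)ccc3OCOC)c(OCOC)c12
F4 | step 7 | 2-(hydroxymethyl)-4-[(phenylsulfanyl)methyl]phenol | OCc1cc(CSc2ccccc2)ccc1O
F5 | step 7 | (2S)-5-hydroxy-6,8-bis{2-hydroxy-5-[(phenylsulfanyl)methyl]benzyl}-7-methoxy-2-phenylchroman-4-one | O=C1C[C@@H](c2ccccc2)Oc2c(Cc3cc(CSc4ccccc4)ccc3O)c(OC)c(Cc3cc(CSc4ccccc4)ccc3O)c(O)c12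
F0 | step 9 | none | none
F6 | step 6 | (2S)-7-methoxy-5-(methoxymethoxy)-2-phenylchroman-4-one | O=C1C[C@@H](c2ccccc2)Oc2cc(OC)cc(OCOC)c12
A1 | alternative 1 | (2S)-5-acetoxy-7-methoxy-6,8-bis{2-(methoxymethoxy)-5-[2-(methoxymethoxy)benzyl]benzyl}-2-phenylchroman-4-one | O=C1C[C@@H](c2ccccc2)Oc2c(Cc3cc(Cc4ccccc4OCOC)ccc3OCOC)c(OC)c(Cc3cc(Cc4ccccc4OCOC)ccc3OCOC)c(OC(C)=O)c12
A2 | alternative 1 | (2S)-5-acetoxy-6,8-bis(chloromethyl)-7-methoxy-2-phenylchroman-4-one | O=C1C[C@@H](c2ccccc2)Oc2c(CCl)c(OC)c(CCl)c(OC(C)=O)c12
A3 | alternative 1 | 2-bromo-1-(methoxymethoxy)-4-[2-(methoxymethoxy)benzyl]benzene | COCOc1ccc(Cc2ccccc2OCOC)cc1Br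
A4 | alternative 2 | 5-ethoxy-3-methoxy-2,4-bis{2-(benzyloxy)-5-[2-(benzyloxy)benzyl]benzyl}phenol | CCOc1cc(O)c(Cc3cc(Cc4ccccc4OCc4ccccc4)ccc3OCc3ccccc3)c(OC)c1Cc3cc(Cc4ccccc4OCc4ccccc4)ccc3OCc3ccccc3
A5 | alternative 2 | 2-{2-(benzyloxy)-5-[2-(benzyloxy)benzyl]benzyl}-3-ethoxycyclobut-2-en-1-one | CCOC1=C(Cc2cc(Cc3ccccc3OCc3ccccc3)ccc2OCc2ccccc2)C(=O)C1
A6 | alternative 2 | 1-(benzyloxy)-4-[2-(benzyloxy)benzyl]-2-(3-methoxyprop-2-yn-1-yl)benzene | COC#CCc1cc(Cc2ccccc2OCc2ccccc2)ccc1OCc1ccccc1
A7 | alternative 3 | 5-hydroxy-7-methoxy-6,8-bis{2-(methoxymethoxy)-5-[2-(methoxymethoxy)benzyl]benzyl}-2-phenyl-4H-chromen-4-one | O=c1cc(-c2ccccc2)oc2c(Cc3cc(Cc4ccccc4OCOC)ccc3OCOC)c(OC)c(Cc3cc(Cc4ccccc4OCOC)ccc3OCOC)c(O)c12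
A8 | alternative 3 | 2-iodo-5-methoxy-4,6-bis{2-(methoxymethoxy)-5-[2-(methoxymethoxy)benzyl]benzyl}benzene-1,3-diol | Oc1c(I)c(O)c(Cc2cc(Cc3ccccc3OCOC)ccc2OCOC)c(OC)c1Cc1cc(Cc2ccccc2OCOC)ccc1OCOC
A9 | alternative 3 | carbon monoxide | [C-]#[O+]
A10 | alternative 3 | phenylacetylene | C#Cc1ccccc1
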